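**Retrosynthetic overview**
1. The (R)-lactol carbon is set last: the racemic 3-hydroxyphthalide is acylated under dynamic kinetic resolution and the acylal is then cleaved by neutral enzymatic alcoholysis. The racemic lactol comes from one aqueous-acid step that unmasks acetal, acetonide and silyl ether.
2. The seven-membered depsidone lactone (ring-A carboxyl to the B2 oxygen) is closed by carbodiimide lactonisation after hydrogenolysis of a ring-A benzyl ester.
3. The strategy rests on ring B (B1 ether carbon, B2 ester-oxygen carbon, B3 hydroxymethyl carbon, B4 phenol carbon, B5 lactone-carbonyl carbon, B6 lactol-bearing carbon). Its B2/B4 oxygens and B5 carboxyl form a resorcylate pattern, so the ring is folded from a dioxinone-masked 2,4-diketo chain by forming B5–B6. B1 already carries the ring-A aryloxy group and B6 the acetal carbon.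
4. The chain is built with the dioxinone as the nucleophile throughout, because an acyl donor bearing the doubly activated B3–H would be deprotonated instead of attacked. The silyloxyethyl-dioxinone dienolate is acylated by an aryloxy Weinreb amide (B2–B3), then the dianion is condensed with methyl dimethoxyacetate (B1–B6). The diaryl ether is a plain phenol alkylation.
5. Ring order: ring A (purchased) → ring B (step 9) → seven-membered lactone (step 11) → five-membered lactol ring (step 12).

Key step: step 9

Assumption: the lactol carbon equilibrates with the ring-opened formyl acid in basic or aqueous neutral media, so the (R) centre is fixed as an acylal and released last under neutral non-aqueous conditions, and the product is kept cold and isolated as a solid.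

Step 1
Reactants: 1 methyl 2,4-dihydroxy-3,6-dimethylbenzoate
Product: 2 methyl 2-hydroxy-4-methoxy-3,6-dimethylbenzoate
Conditions: MeI (1.1 equiv), K2CO3, acetone, reflux
Reagents that add atoms: iodomethane, CI
Why: Williamson etherification is selective for the 4-OH because the 2-OH is held in a hydrogen bond to the ester carbonyl and is flanked by the ester and the 3-methyl group.

Step 2
Reactants: 2 methyl 2-hydroxy-4-methoxy-3,6-dimethylbenzoate
Product: 3 2-hydroxy-4-methoxy-3,6-dimethylbenzoic acid
Conditions: KOH, DMSO/H2O (4:1), 90 °C; then 1 M HCl, 0 °C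
Reagents that add atoms: potassium hydroxide, [K+].[OH-]
Why: Saponification of the hindered, chelated salicylate needs hot KOH in aqueous DMSO, where the acid is protected from decarboxylation as its dianion, and cold acidification then frees it.

Step 3
Reactants: 3 2-hydroxy-4-methoxy-3,6-dimethylbenzoic acid
Product: 4 benzyl 2-hydroxy-4-methoxy-3,6-dimethylbenzoate
Conditions: BnBr, KHCO3, DMF, rt
Reagents that add atoms: benzyl bromide, BrCc1ccccc1
Why: Carboxylate O-alkylation (SN2) with a hydrogencarbonate base that leaves the chelated phenol un-ionised gives a benzyl ester that can later be removed by hydrogenolysis without acid or base.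

Step 4
Reactants: 4 benzyl 2-hydroxy-4-methoxy-3,6-dimethylbenzoate; 5 2-chloro-N-methoxy-N-methylacetamide
Product: 6 benzyl 4-methoxy-2-[2-(methoxy(methyl)amino)-2-oxoethoxy]-3,6-dimethylbenzoate
Conditions: K2CO3, KI (cat.), DMF, 60 °C
Reagents that add atoms: none
Why: Williamson etherification of the phenoxide with the alpha-chloro amide (iodide catalysis) installs the B1 carbon with its aryl ether in place, and the amide alpha-carbon is too weakly acidic for carbonate to trigger a Dieckmann attack on the neighbouring ester.

Step 5
Reactants: 7 2,2,6-trimethyl-4H-1,3-dioxin-4-one; 8 formaldehyde (monomer from cracked paraformaldehyde)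
Product: 9 6-(2-hydroxyethyl)-2,2-dimethyl-4H-1,3-dioxin-4-one
Conditions: LiN(iPr)2, THF, −78 °C; HCHO (gas), −78 °C; AcOH quench
Reagents that add atoms: none
Why: The lithium dienolate of the dioxinone reacts with aldehydes at its gamma-carbon (vinylogous aldol addition), so formaldehyde places the future hydroxymethyl carbon on the 6-methyl carbon, the future B3.

Step 6
Reactants: 9 6-(2-hydroxyethyl)-2,2-dimethyl-4H-1,3-dioxin-4-one
Product: 10 6-[2-(tert-butyldimethylsilyloxy)ethyl]-2,2-dimethyl-4H-1,3-dioxin-4-one
Conditions: TBSCl, imidazole, CH2Cl2, 0 °C to rt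
Reagents that add atoms: tert-butyldimethylsilyl chloride, CC(C)(C)[Si](C)(C)Cl
Why: Standard silylation of the primary alcohol gives an ether that blocks retro-aldol loss of formaldehyde in the enolate steps and is cleaved in the final acid step.

Step 7
Reactants: 10 6-[2-(tert-butyldimethylsilyloxy)ethyl]-2,2-dimethyl-4H-1,3-dioxin-4-one; 6 benzyl 4-methoxy-2-[2-(methoxy(methyl)amino)-2-oxoethoxy]-3,6-dimethylbenzoate
Product: 11 keto-dioxinone: benzyl 2-[4-(tert-butyldimethylsilyloxy)-3-(2,2-dimethyl-4-oxo-4H-1,3-dioxin-6-yl)-2-oxobutoxy]-4-methoxy-3,6-dimethylbenzoate (racemic at B3)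
Conditions: 10 (1.3 equiv), LiN(iPr)2 (1.3 equiv), THF, −78 °C; then 6, −78 to −40 °C; AcOH, −78 °C
Reagents that add atoms: none
Why: Gamma-acylation of the dioxinone dienolate by a Weinreb amide forms the B2–B3 bond, the chelated tetrahedral adduct preventing over-addition and keeping the acidic keto product masked until the quench, while the hindered electron-rich benzyl ester is not attacked at −78 °C.

Step 8
Reactants: 11 keto-dioxinone; 12 methyl 2,2-dimethoxyacetate
Product: 13 aryloxy diketo-dioxinone: dioxinone–CH(CH2OTBS)–CO–CH(OAr)–CO–CH(OMe)2 with Ar = ring A bearing the benzyl ester (keto–enol and diastereomer mixture)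
Conditions: LiN(iPr)2 (3.2 equiv), THF, −78 °C; then 12 (1.2 equiv), −78 to −40 °C; AcOH, −78 °C; crude used directly
Reagents that add atoms: none
Why: Claisen condensation of the keto-dioxinone dianion: the first equivalent of base removes the doubly activated B3–H, the second forms the more reactive terminal enolate at B1, which is acylated by the activated alpha,alpha-dialkoxy ester to form B1–B6, and the third covers the acidic diketone product.

Step 9
Reactants: 13 aryloxy diketo-dioxinone
Product: 15 benzodioxinone diaryl ether (B2–OH free; B6 dimethyl acetal; B3 CH2OTBS; ring-A benzyl ester), via cyclic aldol 14 (not isolated)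
Conditions: Et3N (2 equiv), 4 Å MS, CH2Cl2, rt
Reagents that add atoms: none
Why: Et3N reversibly removes B3–H of 13 to give the vinylogous dienolate of the dioxinone, whose alpha-carbon (B5) adds to the acetal-flanked ketone carbon (B6) to give aldol 14, which loses water across B5–B6 and enolises at B2 to the arene 15. The closest known reaction type is the amine- or carbonate-mediated aldol aromatisation of 2,4-diketo-dioxinones to acetonide-protected resorcylates. Ring B closes by a 6-(enolexo)-exo-trig aldol addition and the dioxinone ring survives as the benzodioxinone. No stereocentre is created, and the racemic B1 and B3 centres of 13 and those of 14 are erased on aromatisation. The step needs the carbon aldol to win over O-cyclisation to a pyranone, over beta-elimination of silanol from the B3 carbanion and over attack on the ring-A ester. The inductively activated ketone beside the acetal, the trans placing of the side chain and the dioxinone carbonyl across C5=C6 (which bars lactone and Claisen closure), the reversibility of any Dieckmann attack from the fully substituted B1 (its product cannot enolise), and a weak amine base at room temperature (no acylketene formation) should secure this.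

Step 10
Reactants: 15 benzodioxinone diaryl ether
Product: 16 ring-A carboxylic acid of 15 (2-aryloxy-4-methoxy-3,6-dimethylbenzoic acid with B2–OH free)
Conditions: H2 (1 atm), Pd/C, EtOAc, rt
Reagents that add atoms: none
Why: Hydrogenolysis of the benzyl ester under neutral conditions frees the ring-A acid while the acetal, silyl ether, acetonide and diaryl ether are inert.

Step 11
Reactants: 16 ring-A carboxylic acid
Product: 17 protected depsidone (seven-membered lactone between ring-A carbonyl and B2–O; benzodioxinone acetonide, dimethyl acetal and TBS ether intact)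
Conditions: DCC, DMAP (cat.), CH2Cl2 (0.005 M), 0 °C to rt
Reagents that add atoms: none
Why: Carbodiimide (Steglich-type) lactonisation of a 2-(2-hydroxyphenoxy)benzoic acid, the classical depsidone ring closure, forms the seven-membered lactone at B2–OH, the only free hydroxyl in the molecule.

Step 12
Reactants: 17 protected depsidone
Product: 18 racemic lactol (the target constitution, racemic at the lactol carbon)
Conditions: 2 M aq. HCl/THF (1:3), rt
Reagents that add atoms: water, O
Why: Aqueous acid hydrolyses the dimethyl acetal and the silyl ether, and the hydrate of the freed aldehyde then takes over the neighbouring acyl group of the benzodioxinone (5-exo-trig transacylation with loss of acetone) to give the 3-hydroxyphthalide and the B4 phenol, the lactol carbon forming as a racemate at this stage.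

Step 13
Reactants: 18 racemic lactol
Product: 19 (R)-bis-propanoate: propanoyl ester at the B3 CH2O group and (R)-propanoyloxy acylal at the lactol carbon
Conditions: (EtCO)2O (2.2 equiv), benzotetramisole (10 mol%, the antipode that gives the (R)-acylal, fixed by a test run), iPr2NEt, CHCl3, 0 °C
Reagents that add atoms: propanoic anhydride, CCC(=O)OC(=O)CC
Why: Acylative dynamic kinetic resolution of a 3-hydroxyphthalide (isothiourea-catalysed enantioselective O-acylation): the amine equilibrates the lactol enantiomers through the ring-opened formyl carboxylate while the chiral acyl isothiouronium acylates one of them faster, so the catalyst sets the acylal centre as (R), the primary alcohol is esterified alongside and the chelated, hindered B4 phenol should stay free.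

Step 14
Reactants: 19 (R)-bis-propanoate
Product: 20 target, (R)-lactol depsidone
Conditions: immobilised Burkholderia cepacia lipase, n-BuOH (6 equiv), MTBE, 20 °C; filter, concentrate cold, crystallise
Reagents that add atoms: none
Why: Lipase-catalysed transesterification (alcoholysis) cleaves both propanoates at the acyl C–O bond through acyl-enzyme intermediates, so no bond to the lactol carbon breaks and the (R) configuration from step 13 is retained, while the neutral non-aqueous medium without base keeps ring–chain tautomerism slow.

**Compound list**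
1 | methyl 2,4-dihydroxy-3,6-dimethylbenzoate | COC(=O)c1c(C)cc(O)c(C)c1O | starting material
2 | methyl 2-hydroxy-4-methoxy-3,6-dimethylbenzoate | COC(=O)c1c(C)cc(OC)c(C)c1O | intermediate
3 | 2-hydroxy-4-methoxy-3,6-dimethylbenzoic acid | OC(=O)c1c(C)cc(OC)c(C)c1O | intermediate
4 | benzyl 2-hydroxy-4-methoxy-3,6-dimethylbenzoate | O=C(OCc1ccccc1)c1c(C)cc(OC)c(C)c1O | intermediate
5 | 2-chloro-N-methoxy-N-methylacetamide | CON(C)C(=O)CCl | starting material
6 | benzyl 4-methoxy-2-[2-(methoxy(methyl)amino)-2-oxoethoxy]-3,6-dimethylbenzoate | CON(C)C(=O)COc1c(C)c(OC)cc(C)c1C(=O)OCc1ccccc1 | intermediate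
7 | 2,2,6-trimethyl-4H-1,3-dioxin-4-one | CC1=CC(=O)OC(C)(C)O1 | starting material
8 | formaldehyde (from paraformaldehyde) | C=O | starting material
9 | 6-(2-hydroxyethyl)-2,2-dimethyl-4H-1,3-dioxin-4-one | CC1(C)OC(=O)C=C(CCO)O1 | intermediate
10 | 6-[2-(tert-butyldimethylsilyloxy)ethyl]-2,2-dimethyl-4H-1,3-dioxin-4-one | CC1(C)OC(=O)C=C(CCO[Si](C)(C)C(C)(C)C)O1 | intermediate
11 | keto-dioxinone, racemic at B3 | CC1(C)OC(=O)C=C(O1)C(CO[Si](C)(C)C(C)(C)C)C(=O)COc1c(C)c(OC)cc(C)c1C(=O)OCc1ccccc1 | intermediate
12 | methyl 2,2-dimethoxyacetate | COC(OC)C(=O)OC | starting material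
13 | aryloxy diketo-dioxinone (key-step precursor, keto–enol mixture) | CC1(C)OC(=O)C=C(O1)C(CO[Si](C)(C)C(C)(C)C)C(=O)C(Oc1c(C)c(OC)cc(C)c1C(=O)OCc1ccccc1)C(=O)C(OC)OC | intermediate
14 | cyclic aldol adduct (B5–B6 bond formed, before dehydration; not isolated) | CC1(C)OC(=O)C2C(O1)=C(CO[Si](C)(C)C(C)(C)C)C(=O)C(Oc1c(C)c(OC)cc(C)c1C(=O)OCc1ccccc1)C2(O)C(OC)OC | intermediate
15 | benzodioxinone diaryl ether with free B2–OH and B6 dimethyl acetal (key-step product) | CC1(C)Oc2c(CO[Si](C)(C)C(C)(C)C)c(O)c(Oc3c(C)c(OC)cc(C)c3C(=O)OCc3ccccc3)c(C(OC)OC)c2C(=O)O1 | intermediate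
16 | ring-A carboxylic acid of 15 | CC1(C)Oc2c(CO[Si](C)(C)C(C)(C)C)c(O)c(Oc3c(C)c(OC)cc(C)c3C(=O)O)c(C(OC)OC)c2C(=O)O1 | intermediate
17 | protected depsidone (acetonide, dimethyl acetal, TBS ether) | COc1cc(C)c2c(c1C)Oc1c(C(OC)OC)c3C(=O)OC(C)(C)Oc3c(CO[Si](C)(C)C(C)(C)C)c1OC2=O | intermediate
18 | racemic lactol depsidone | COc1cc(C)c2c(c1C)Oc1c(c(CO)c(O)c3c1C(O)OC3=O)OC2=O | intermediate
19 | (R)-bis-propanoate (CH2O-propanoyl and lactol O-propanoyl) | COc1cc(C)c2c(c1C)Oc1c(c(COC(=O)CC)c(O)c3c1[C@H](OC(=O)CC)OC3=O)OC2=O | intermediate
20 | target: depsidone with ring A (OMe, two Me) and ring B (CH2OH, OH) fused to the (R)-3-hydroxyphthalide lactol | COc1cc(C)c2c(c1C)Oc1c(c(CO)c(O)c3c1[C@H](O)OC3=O)OC2=O | target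

**Step count**
Total: 14 steps. Longest linear sequence: 12 steps (steps 1–4, then 7–14).

**Steps most likely to fail**

1. Step 9 (key step). Beta-elimination of silanol from the B3 carbanion, O-cyclisation to a pyranone, or steric slowing of the aldol by the B3 substituent may outrun ring closure. The fallback leaves the hydroxymethyl carbon out of the chain and adds it to the arene afterwards. It sets out from 6 (with 7) and returns at 15.
 - The dienolate of 7 (LiN(iPr)2, THF, −78 °C) is acylated by 6 to the unsubstituted keto-dioxinone F1.
 - Its dianion is condensed with 12 to the unsubstituted diketo-dioxinone F2.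
 - Et3N in CH2Cl2 folds this to the B3-unsubstituted benzodioxinone phenol F3, the parent case of this aromatisation.
 - Magnesium-mediated ortho-formylation of the B2 phenol (MgCl2, Et3N, paraformaldehyde, MeCN, reflux) can only go to B3, since B1 is blocked, and gives the salicylaldehyde F4.
 - NaBH4 (THF/EtOH, 0 °C) gives the benzylic alcohol F5.
 - TBSCl/imidazole silylates the primary alcohol selectively and returns 15.

2. Step 14. The lipase may turn over the hindered acylal slowly, and the freed lactol may lose configuration through ring opening during a long contact time. The fallback sets out from 18 and returns at 20. The racemic lactol 18 is separated directly on an immobilised polysaccharide chiral phase by preparative SFC at low temperature with an acidified modifier. The (S)-fraction is racemised by brief contact with Et3N and recycled. No new compound is made (F0).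

3. Step 8. The terminal B1 enolate of the dianion may attack the neighbouring ring-A benzyl ester (Dieckmann closure to a 3-hydroxybenzofuran) or be quenched by proton transfer before the Claisen acylation. The fallback carries ring A as a lithium carboxylate, which is not an electrophile. It sets out from 6 and returns at 16.
 - Hydrogenolysis of 6 (H2, Pd/C, EtOAc) gives the carboxylic acid Weinreb amide F6.
 - Its lithium salt (LiN(SiMe3)2, 1 equiv) is acylated by the dienolate of 10 to the keto-dioxinone acid F7.
 - LiN(iPr)2 (4.2 equiv) and 12 give the diketo-dioxinone acid F8.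
 - Et3N in CH2Cl2 aromatises this to 16, ready for the lactonisation of step 11.

**Further compounds**
F1 | step 9 | benzyl 2-[3-(2,2-dimethyl-4-oxo-4H-1,3-dioxin-6-yl)-2-oxopropoxy]-4-methoxy-3,6-dimethylbenzoate | CC1(C)OC(=O)C=C(O1)CC(=O)COc1c(C)c(OC)cc(C)c1C(=O)OCc1ccccc1
F2 | step 9 | diketo-dioxinone without the B3 substituent | CC1(C)OC(=O)C=C(O1)CC(=O)C(Oc1c(C)c(OC)cc(C)c1C(=O)OCc1ccccc1)C(=O)C(OC)OC
F3 | step 9 | B3-unsubstituted benzodioxinone phenol | CC1(C)Oc2cc(O)c(Oc3c(C)c(OC)cc(C)c3C(=O)OCc3ccccc3)c(C(OC)OC)c2C(=O)O1
F4 | step 9 | B3-formyl benzodioxinone phenol | CC1(C)Oc2c(C=O)c(O)c(Oc3c(C)c(OC)cc(C)c3C(=O)OCc3ccccc3)c(C(OC)OC)c2C(=O)O1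
F5 | step 9 | B3-hydroxymethyl benzodioxinone phenol | CC1(C)Oc2c(CO)c(O)c(Oc3c(C)c(OC)cc(C)c3C(=O)OCc3ccccc3)c(C(OC)OC)c2C(=O)O1
F0 | step 14 | none | none
F6 | step 8 | 4-methoxy-2-[2-(methoxy(methyl)amino)-2-oxoethoxy]-3,6-dimethylbenzoic acid | CON(C)C(=O)COc1c(C)c(OC)cc(C)c1C(=O)O
F7 | step 8 | keto-dioxinone with free ring-A carboxylic acid | CC1(C)OC(=O)C=C(O1)C(CO[Si](C)(C)C(C)(C)C)C(=O)COc1c(C)c(OC)cc(C)c1C(=O)O
F8 | step 8 | diketo-dioxinone with free ring-A carboxylic acid | CC1(C)OC(=O)C=C(O1)C(CO[Si](C)(C)C(C)(C)C)C(=O)C(Oc1c(C)c(OC)cc(C)c1C(=O)O)C(=O)C(OC)OC
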